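all flasks: starting material 0.20 M; enzyme 20 µM

| charge | added ligand | remark |
|---|---|---|
| Saturday's | 20 µM | run made earlier |
| Tuesday's | 30 µM | run made earlier |
| flask | 40 µM |  |

| Saturday's: time / h | Saturday's: target / % | Tuesday's: time / h | Tuesday's: target / % |
|---|---|---|---|
| 0.667 | 2.5 | 0.667 | 1.4 |
| 1.33 | 6.2 | 1.33 | 5.6 |
| 2.50 | 11.0 | 2.50 | 9.4 |
| 5.00 | 20.3 | 5.00 | 18.1 |
| 10.0 | 34.7 | 10.0 | 31.3 |

(readings scatter by 0.5 percentage points)

- factor on the rate of making target when 10 % of the starting material are converted if enzyme is charged twice over
- factor on the rate when 10 % of the starting material are converted if enzyme is charged at 4.0 µM instead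

- no earlier run changes the charge of enzyme; that part of a forecast is a guess

**The question.** I expected a small charge of enzyme, 4.0 µM against 20 µM, to reach 10 % conversion late, so I asked what that lateness costs the rate.

**Start rate.** Tuesday's run made 9.4 % of target by 2.50 h, a rate constant per starting material of 0.0395 h⁻¹. Between Saturday's 20 µM of added ligand and Tuesday's 30 µM, the logarithmic conversion at 10.0 h shrank by a factor of 0.881. I applied that factor once more for the flask's 40 µM, which put 10 % conversion at about 3.03 h.

**The fade.** Dividing out the starting material still left a slowing in Saturday's run: the constant fell from 0.0498 h⁻¹ early to 0.0399 h⁻¹ late, a rough reading given the scatter. I took this as a loss of activity on the clock and read from it 18.5 h, the fade half-time: the time in which that constant halves.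

**The count.** No run had changed the enzyme, so proportionality was my guess. On that guess the small charge needed 15.1 h, which is 0.656 fade half-times later than the flask, a further factor of 0.635. I committed to 0.127 for the small charge and, by the same count, 2.12 for the doubled one.

**The forecast.** It gave 2.1 for the doubled charge and 0.19 for the small one, the second above mine, and said: “Proportionality to enzyme is assumed”.

**The flask.** For the doubled charge the simulation gave 2.44, above my figure, and for the small charge 0.134 against my 0.127. In the flask at 1.50 h, idle complex, an off-cycle form, held 48.3 % of the enzyme charged.

    enzyme + added ligand ⇌ idle complex, settled at all times (K = 35000 M⁻¹)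
    enzyme ⇌ dormant form (K = 1.40, k = 0.0920 h⁻¹)
    starting material + enzyme → target + enzyme, rate k3*[starting material]*[enzyme]/(1 + ([starting material]/Km3)) (0.0560 M, k = 16000 M⁻¹ h⁻¹)

Between 1.50 h and 15.0 h my fade half-time gave a factor of 0.603. The flask's free enzyme went from 45.5 % to 31.7 % of the charge, a factor of 0.697, and stood at 28.0 % after 150 h.

The readings stem from a simulated flask from invented constants.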